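**Retrosynthetic overview**

1. The stearate, the free C19 acid and the C4 methyl group (C18) are late: lipase stearoylation of the C15 alcohol, thiolate cleavage of a C19 methyl ester, and reductive methylation of a ring A C3=C4–C19 enoate.
2. Key disconnection: ring A is a Diels–Alder ring. One thermal intramolecular [4+2] forms C5–C10 and C1–C2 from the diene ester C5=C4(CO2Me)–C3=C2 and the isopropenyl group C10(=C1H2)–C20H3. Carbons C6–C9 are the tether, so the C5–C10 bond closes ring B and, with C1–C2, ring A; both rings form in this step and no ring exists before it.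
3. Enabling feature: the C19 carboxyl on C4 (it makes C3=C4–C19 an enoate retron and the diene electron-poor); C10 bearing only the C20 methyl and the ring methylene C1 (a latent isopropenyl group); and the C9 stereocentre next to C10 on the tether, which relays absolute configuration. The exocyclic C8=C17 alkene is present from the start and sits only two atoms from the diene, so it cannot compete.
4. Triene: C5=C4 by bromo-Horner–Wadsworth–Emmons olefination of a C5 aldehyde, C3=C2 by Stille vinylation. The skipped diene C8(=C17)–C9–C10(=C1) comes from a copper-catalysed enantioselective SN2′ coupling of an alkenylaluminium with the allylic phosphate of oxidised (S)-citronellol, which supplies C9–C16, C10, C1, C20 and the 13S centre.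

Key step: step 10

Remark: positions are given in labdane numbering; the target is read as the 15-stearate of (13S)-15-hydroxylabd-8(17)-en-19-oic acid (5α-H, 9β side chain, 10β-methyl, axial 4β-carboxyl), and 1, 5, 10 and 21 are taken as purchased.

**Route**

Step 1
Reactants: 1 (S)-citronellol
Product: 2 triisopropyl{[(3S)-3,7-dimethyloct-6-en-1-yl]oxy}silane
Conditions: TIPSCl, imidazole, DMF, 25 °C
Reagents that add atoms: triisopropylsilyl chloride, CC(C)[Si](Cl)(C(C)C)C(C)C
Why: Silyl ether formation at the primary alcohol; the TIPS group should survive the organoaluminium, base, heat and Li/NH3 steps and stay on when the TBS ether is removed in step 5, and the C13 centre is untouched.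

Step 2
Reactants: 2 triisopropyl{[(3S)-3,7-dimethyloct-6-en-1-yl]oxy}silane
Product: 3 (2E,6S)-2,6-dimethyl-8-[(triisopropylsilyl)oxy]oct-2-en-1-ol
Conditions: SeO2 (cat.), t-BuOOH, CH2Cl2, 25 °C
Reagents that add atoms: selenium dioxide (catalytic oxygen carrier), O=[Se]=O; tert-butyl hydroperoxide (stoichiometric oxygen source), CC(C)(C)OO
Why: Riley allylic oxidation (ene reaction, then [2,3]-sigmatropic shift) should hydroxylate the (E)-methyl group of the trisubstituted alkene, which fixes the E geometry and marks the future C1.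

Step 3
Reactants: 3 (2E,6S)-2,6-dimethyl-8-[(triisopropylsilyl)oxy]oct-2-en-1-ol
Product: 4 diethyl (2E,6S)-2,6-dimethyl-8-[(triisopropylsilyl)oxy]oct-2-en-1-yl phosphate
Conditions: ClP(O)(OEt)2, Et3N, DMAP (cat.), CH2Cl2, 0 °C
Reagents that add atoms: diethyl chlorophosphate, CCOP(=O)(Cl)OCC
Why: O-Phosphorylation of the primary allylic alcohol installs the leaving group for copper-catalysed SN2′ substitution; no stereocentre changes.

Step 4
Reactants: 4 diethyl (2E,6S)-2,6-dimethyl-8-[(triisopropylsilyl)oxy]oct-2-en-1-yl phosphate; 5 tert-butyldimethyl(pent-4-yn-1-yloxy)silane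
Product: 7 (5R,8S)-1-[(tert-butyldimethylsilyl)oxy]-8-methyl-4-methylidene-5-(prop-1-en-2-yl)-10-[(triisopropylsilyl)oxy]decane, via alkenylaluminium 6 (not isolated)
Conditions: 5, i-Bu2AlH, NiCl2(dppp) (3 mol %), THF, 22 °C; then 4, CuCl2·2H2O (5 mol %), chiral sulfonate-bearing imidazolinium salt (N-heterocyclic carbene precursor, 5.5 mol %), THF, −15 °C
Reagents that add atoms: none
Why: α-Selective nickel-catalysed hydroalumination gives the 1,1-disubstituted alkenylaluminium, which the carbene–copper catalyst should transfer to C9 in an enantioselective allylic substitution (SN2′); this forms the C8–C9 bond, the C9 stereocentre (catalyst control, ligand enantiomer chosen for 9R, C13 too remote to interfere) and the isopropenyl group in one operation.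

Step 5
Reactants: 7 (5R,8S)-1-[(tert-butyldimethylsilyl)oxy]-8-methyl-4-methylidene-5-(prop-1-en-2-yl)-10-[(triisopropylsilyl)oxy]decane
Product: 8 (5R,8S)-8-methyl-4-methylidene-5-(prop-1-en-2-yl)-10-[(triisopropylsilyl)oxy]decan-1-ol
Conditions: PPTS (cat.), MeOH, 25 °C
Reagents that add atoms: none
Why: Acid-catalysed methanolysis (selective desilylation) should remove the primary TBS ether well before the bulkier primary TIPS ether; stereocentres are untouched.

Step 6
Reactants: 8 (5R,8S)-8-methyl-4-methylidene-5-(prop-1-en-2-yl)-10-[(triisopropylsilyl)oxy]decan-1-ol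
Product: 9 (5R,8S)-8-methyl-4-methylidene-5-(prop-1-en-2-yl)-10-[(triisopropylsilyl)oxy]decanal
Conditions: Dess–Martin periodinane, CH2Cl2, 0 → 25 °C
Reagents that add atoms: none
Why: Dess–Martin oxidation gives the C5 aldehyde under non-basic conditions that should leave the bis-allylic C9–H and both alkenes alone.

Step 7
Reactants: 10 methyl [bis(2,2,2-trifluoroethoxy)phosphoryl]acetate
Product: 12 methyl bromo[bis(2,2,2-trifluoroethoxy)phosphoryl]acetate, via sodium phosphonoacetate 11 (not isolated)
Conditions: NaH, THF, 0 °C; then added to Br2, THF, −78 °C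
Reagents that add atoms: bromine, BrBr
Why: Electrophilic α-bromination of the stabilised phosphonate carbanion; inverse addition to bromine at low temperature should limit proton exchange and dibromination.

Step 8
Reactants: 9 (5R,8S)-8-methyl-4-methylidene-5-(prop-1-en-2-yl)-10-[(triisopropylsilyl)oxy]decanal; 12 methyl bromo[bis(2,2,2-trifluoroethoxy)phosphoryl]acetate
Product: 14 methyl (2E,7R,10S)-2-bromo-10-methyl-6-methylidene-7-(prop-1-en-2-yl)-12-[(triisopropylsilyl)oxy]dodec-2-enoate, via potassium bromophosphonate 13 (not isolated)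
Conditions: 12, t-BuOK, 18-crown-6, THF, −78 °C; then 9, −78 °C
Reagents that add atoms: none
Why: Horner–Wadsworth–Emmons olefination with a bis(trifluoroethyl) phosphonate under dissociating, kinetically controlled (Still–Gennari-type) conditions should place the aldehyde residue cis to the ester, giving the (E)-α-bromo enoate with C6 cis to C19 across the new C5=C4 bond.

Step 9
Reactants: 14 methyl (2E,7R,10S)-2-bromo-10-methyl-6-methylidene-7-(prop-1-en-2-yl)-12-[(triisopropylsilyl)oxy]dodec-2-enoate
Product: 15 methyl (2Z,7R,10S)-2-ethenyl-10-methyl-6-methylidene-7-(prop-1-en-2-yl)-12-[(triisopropylsilyl)oxy]dodec-2-enoate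
Conditions: tributyl(vinyl)stannane, Pd(PPh3)4 (5 mol %), CuI (10 mol %), BHT, DMF, 40 °C
Reagents that add atoms: tributyl(vinyl)stannane, C=C[Sn](CCCC)(CCCC)CCCC
Why: Stille coupling should replace the vinylic bromine by the vinyl group (C3=C2) with retention of alkene geometry, giving the diene ester whose tether carbon C6 lies on the outside of the diene.

Step 10
Reactants: 15 methyl (2Z,7R,10S)-2-ethenyl-10-methyl-6-methylidene-7-(prop-1-en-2-yl)-12-[(triisopropylsilyl)oxy]dodec-2-enoate
Product: 16 methyl (4aR,5S,8aR)-4a-methyl-6-methylidene-5-{(3S)-3-methyl-5-[(triisopropylsilyl)oxy]pentyl}-3,4,4a,5,6,7,8,8a-octahydronaphthalene-1-carboxylate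
Conditions: toluene (0.01 M), BHT (cat.), sealed tube, 150 °C
Reagents that add atoms: none
Why: Thermal, concerted but asynchronous [4+2] cycloaddition (type 1 intramolecular Diels–Alder reaction) of the (2Z)-2-(methoxycarbonyl)-1,3-diene C5=C4–C3=C2 with the isopropenyl alkene C10=C1 forms C5–C10 and C1–C2 in one operation, the LUMO-lowered diene ester pairing with the electron-rich 1,1-dialkyl alkene. The closest known reaction type is the thermal cyclisation of 1,7,9-decatrienes that carry a 2-substituted diene and an isopropenyl dienophile to angular-methyl octalins, together with the enhanced Diels–Alder reactivity of 2-alkoxycarbonyl dienes. Ring B is closed by the C5–C10 bond as the six-membered tether ring C5–C6–C7–C8–C9–C10 (fused mode, both π systems exocyclic to it), and ring A is the new cyclohexene closed by C5–C10 together with C1–C2. C10 and C5 are created: their trans relationship (10β-methyl, 5α-H) should follow from the anti chair-like transition state with diene and dienophile both pseudo-equatorial on the forming ring B, because the C19 ester on C4, cis to C6, acts as a steering substituent whose 1,3-allylic strain with the tether disfavours the syn (cis-fused) arrangement, and their absolute configuration is relayed from C9, whose side chain sits pseudo-equatorially with C9–H near the plane of the isopropenyl group. The step also needs the fused rather than the bridged orientation and reaction at C10=C1 rather than at C8=C17, both secured by the four-atom tether (the C8 methylene is only two atoms from the diene), and an (E)-diene at C5, secured by the (2Z)-enoate geometry set in steps 8 and 9. No Lewis acid is used, because polarising the ester would favour the electronically preferred but unwanted union of C5 with C1.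

Step 11
Reactants: 16 methyl (4aR,5S,8aR)-4a-methyl-6-methylidene-5-{(3S)-3-methyl-5-[(triisopropylsilyl)oxy]pentyl}-3,4,4a,5,6,7,8,8a-octahydronaphthalene-1-carboxylate
Product: 18 methyl (1S,4aR,5S,8aR)-1,4a-dimethyl-6-methylidene-5-{(3S)-3-methyl-5-[(triisopropylsilyl)oxy]pentyl}decahydronaphthalene-1-carboxylate, via lithium ester enolate 17 (not isolated)
Conditions: Li, NH3(l)/THF, t-BuOH (1 equiv), −78 °C; then MeI, −78 → −33 °C
Reagents that add atoms: iodomethane, CI
Why: Dissolving-metal (Birch-type) reductive alkylation of the α,β-unsaturated ester: reduction with protonation at C3 gives the exocyclic ester enolate at C4, which iodomethane should attack from the α face, away from the 1,3-diaxial C10 methyl group, so that C18 becomes equatorial (α) and the C19 ester axial (β).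

Step 12
Reactants: 18 methyl (1S,4aR,5S,8aR)-1,4a-dimethyl-6-methylidene-5-{(3S)-3-methyl-5-[(triisopropylsilyl)oxy]pentyl}decahydronaphthalene-1-carboxylate
Product: 19 (1S,4aR,5S,8aR)-1,4a-dimethyl-6-methylidene-5-{(3S)-3-methyl-5-[(triisopropylsilyl)oxy]pentyl}decahydronaphthalene-1-carboxylic acid
Conditions: NaSEt, DMF, 90 °C; then aqueous HCl (work-up)
Reagents that add atoms: none
Why: SN2 demethylation by thiolate at the ester methyl carbon should cleave the hindered axial ester without attack at its shielded carbonyl; no stereocentre is touched.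

Step 13
Reactants: 19 (1S,4aR,5S,8aR)-1,4a-dimethyl-6-methylidene-5-{(3S)-3-methyl-5-[(triisopropylsilyl)oxy]pentyl}decahydronaphthalene-1-carboxylic acid
Product: 20 (1S,4aR,5S,8aR)-5-[(3S)-5-hydroxy-3-methylpentyl]-1,4a-dimethyl-6-methylidenedecahydronaphthalene-1-carboxylic acid (imbricatolic acid)
Conditions: TBAF, THF, 25 °C; then aqueous NH4Cl (work-up)
Reagents that add atoms: none
Why: Fluoride-induced desilylation of the TIPS ether should free the C15 alcohol without affecting the acid or the exocyclic alkene.

Step 14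
Reactants: 20 imbricatolic acid; 21 vinyl stearate (ethenyl octadecanoate)
Product: 22 (1S,4aR,5S,8aR)-1,4a-dimethyl-6-methylidene-5-[(3S)-3-methyl-5-(octadecanoyloxy)pentyl]decahydronaphthalene-1-carboxylic acid (target)
Conditions: Novozym 435 (immobilised Candida antarctica lipase B), MTBE, 40 °C
Reagents that add atoms: none
Why: Lipase-catalysed irreversible transesterification should acylate the unhindered primary C15 alcohol, while the hindered tertiary C19 carboxylic acid is not a substrate, so the acid needs no protection.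

**Compound list**

1 | (S)-citronellol, (3S)-3,7-dimethyloct-6-en-1-ol | CC(C)=CCC[C@H](C)CCO | starting material
2 | triisopropyl{[(3S)-3,7-dimethyloct-6-en-1-yl]oxy}silane | CC(C)=CCC[C@H](C)CCO[Si](C(C)C)(C(C)C)C(C)C | intermediate
3 | (2E,6S)-2,6-dimethyl-8-[(triisopropylsilyl)oxy]oct-2-en-1-ol | OC/C(C)=C/CC[C@H](C)CCO[Si](C(C)C)(C(C)C)C(C)C | intermediate
4 | diethyl (2E,6S)-2,6-dimethyl-8-[(triisopropylsilyl)oxy]oct-2-en-1-yl phosphate | CCOP(=O)(OCC)OC/C(C)=C/CC[C@H](C)CCO[Si](C(C)C)(C(C)C)C(C)C | intermediate
5 | tert-butyldimethyl(pent-4-yn-1-yloxy)silane | C#CCCCO[Si](C)(C)C(C)(C)C | starting material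
6 | diisobutyl{5-[(tert-butyldimethylsilyl)oxy]pent-1-en-2-yl}aluminium (not isolated) | C=C(CCCO[Si](C)(C)C(C)(C)C)[Al](CC(C)C)CC(C)C | intermediate
7 | (5R,8S)-1-[(tert-butyldimethylsilyl)oxy]-8-methyl-4-methylidene-5-(prop-1-en-2-yl)-10-[(triisopropylsilyl)oxy]decane (skipped diene, 9R and 13S in labdane numbering) | C=C(C)[C@H](C(=C)CCCO[Si](C)(C)C(C)(C)C)CC[C@H](C)CCO[Si](C(C)C)(C(C)C)C(C)C | intermediate
8 | (5R,8S)-8-methyl-4-methylidene-5-(prop-1-en-2-yl)-10-[(triisopropylsilyl)oxy]decan-1-ol | C=C(C)[C@H](C(=C)CCCO)CC[C@H](C)CCO[Si](C(C)C)(C(C)C)C(C)C | intermediate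
9 | (5R,8S)-8-methyl-4-methylidene-5-(prop-1-en-2-yl)-10-[(triisopropylsilyl)oxy]decanal | C=C(C)[C@H](C(=C)CCC=O)CC[C@H](C)CCO[Si](C(C)C)(C(C)C)C(C)C | intermediate
10 | methyl [bis(2,2,2-trifluoroethoxy)phosphoryl]acetate | COC(=O)CP(=O)(OCC(F)(F)F)OCC(F)(F)F | starting material
11 | sodium salt of 10, carbanion at the α-carbon (not isolated) | [Na+].COC(=O)[CH-]P(=O)(OCC(F)(F)F)OCC(F)(F)F | intermediate
12 | methyl bromo[bis(2,2,2-trifluoroethoxy)phosphoryl]acetate | COC(=O)C(Br)P(=O)(OCC(F)(F)F)OCC(F)(F)F | intermediate
13 | potassium salt of 12, carbanion at the α-carbon (not isolated) | [K+].COC(=O)[C-](Br)P(=O)(OCC(F)(F)F)OCC(F)(F)F | intermediate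
14 | methyl (2E,7R,10S)-2-bromo-10-methyl-6-methylidene-7-(prop-1-en-2-yl)-12-[(triisopropylsilyl)oxy]dodec-2-enoate (tether cis to the ester) | COC(=O)/C(Br)=C\CCC(=C)[C@@H](C(C)=C)CC[C@H](C)CCO[Si](C(C)C)(C(C)C)C(C)C | intermediate
15 | methyl (2Z,7R,10S)-2-ethenyl-10-methyl-6-methylidene-7-(prop-1-en-2-yl)-12-[(triisopropylsilyl)oxy]dodec-2-enoate (triene) | COC(=O)/C(C=C)=C\CCC(=C)[C@@H](C(C)=C)CC[C@H](C)CCO[Si](C(C)C)(C(C)C)C(C)C | intermediate
16 | methyl (4aR,5S,8aR)-4a-methyl-6-methylidene-5-{(3S)-3-methyl-5-[(triisopropylsilyl)oxy]pentyl}-3,4,4a,5,6,7,8,8a-octahydronaphthalene-1-carboxylate (trans-fused; 5α-H, 10β-methyl, 9β side chain, C3=C4 enoate) | C=C1CC[C@@H]2[C@](C)(CCC=C2C(=O)OC)[C@H]1CC[C@H](C)CCO[Si](C(C)C)(C(C)C)C(C)C | intermediate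
17 | lithium enolate of the C19 methyl ester, C4=C19 exocyclic to ring A of the trans-decalin (not isolated) | C=C1CC[C@@H]2[C@](C)(CCCC2=C(OC)[O-])[C@H]1CC[C@H](C)CCO[Si](C(C)C)(C(C)C)C(C)C.[Li+] | intermediate
18 | methyl (1S,4aR,5S,8aR)-1,4a-dimethyl-6-methylidene-5-{(3S)-3-methyl-5-[(triisopropylsilyl)oxy]pentyl}decahydronaphthalene-1-carboxylate | C=C1CC[C@@H]2[C@](C)(CCC[C@]2(C)C(=O)OC)[C@H]1CC[C@H](C)CCO[Si](C(C)C)(C(C)C)C(C)C | intermediate
19 | (1S,4aR,5S,8aR)-1,4a-dimethyl-6-methylidene-5-{(3S)-3-methyl-5-[(triisopropylsilyl)oxy]pentyl}decahydronaphthalene-1-carboxylic acid | C=C1CC[C@@H]2[C@](C)(CCC[C@]2(C)C(=O)O)[C@H]1CC[C@H](C)CCO[Si](C(C)C)(C(C)C)C(C)C | intermediate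
20 | imbricatolic acid, (1S,4aR,5S,8aR)-5-[(3S)-5-hydroxy-3-methylpentyl]-1,4a-dimethyl-6-methylidenedecahydronaphthalene-1-carboxylic acid | C=C1CC[C@@H]2[C@](C)(CCC[C@]2(C)C(=O)O)[C@H]1CC[C@H](C)CCO | intermediate
21 | vinyl stearate, ethenyl octadecanoate | C=COC(=O)CCCCCCCCCCCCCCCCC | starting material
22 | (1S,4aR,5S,8aR)-1,4a-dimethyl-6-methylidene-5-[(3S)-3-methyl-5-(octadecanoyloxy)pentyl]decahydronaphthalene-1-carboxylic acid | C=C1CC[C@@H]2[C@](C)(CCC[C@]2(C)C(=O)O)[C@H]1CC[C@H](C)CCOC(=O)CCCCCCCCCCCCCCCCC | target

**Step count**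

Total: 14 steps. Longest linear sequence: 13 steps from (S)-citronellol (steps 1–6 and 8–14); step 7 is a one-step reagent branch.

**Steps most likely to fail**

Step 10 (key cycloaddition). The anti and syn transition states may not be separated well enough at the temperature the unactivated dienophile needs, so that cis-fused adduct forms, and the C9 centre may bias the two faces only moderately. The fallback takes the C5 centre out of the cycloaddition; it sets out from 9 and comes back at 16. Aldehyde 9 would be homologated with methyl diazoacetate and SnCl2 (Roskamp reaction) to the β-keto ester F1. Conjugate addition of F1 to methyl propiolate and lactonisation would give the 6-alkyl-2-pyranone-5-carboxylate F2. On heating, pyranone Diels–Alder addition to the isopropenyl group and loss of CO2 would form the same C5–C10 and C1–C2 bonds but leave C5 trigonal in the cyclohexa-1,3-diene ester F3, so that only C10 is set in the cycloaddition, again under the influence of C9. 1,4-Hydrogenation of the s-cis diene of F3 with Cr(CO)3(naphthalene) and H2, which spares the isolated C8=C17 alkene, should deliver hydrogen to C2 and C5 from the α face, opposite the C10 methyl group, and give 16 with the trans ring fusion.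

Step 4 (allylic substitution). Direct SN2 substitution may compete with the SN2′ path, and enantio-induction may be low, because the allylic phosphate carries a methyl group on the central carbon. The fallback makes the C8–C9 bond by catalytic asymmetric allylboration; it sets out from 3 and comes back at 7. Alcohol 3 would be borylated with B2pin2 and Pd(MeCN)4(BF4)2 to the (E)-allylboronate F4. Addition of F4 to 4-[(tert-butyldimethylsilyl)oxy]butanal under a chiral phosphoric acid (TRIP, enantiomer chosen for 9R) through a closed chair transition state would give the anti homoallylic alcohol F5, with the C9 centre and the isopropenyl group in place. Dess–Martin oxidation to the β,γ-unsaturated ketone F6 and non-basic methylenation with Cp2TiMe2 in toluene at 65 °C would give 7.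

Step 11 (reductive methylation). Over-reduction, or protonation of the enolate by ammonia before it is methylated, would erode the yield and leave C4 unmethylated. The fallback separates the two events; it sets out from 16 and comes back at 18. Conjugate reduction of 16 with Mg in MeOH would give the saturated ester F7 as C4 epimers. Deprotonation with LiN(i-Pr)2 in THF at −78 °C and alkylation with MeI, again from the α face of the exocyclic enolate, would give 18.

**Further compounds**

F1 | step 10 | methyl (7R,10S)-10-methyl-6-methylidene-3-oxo-7-(prop-1-en-2-yl)-12-[(triisopropylsilyl)oxy]dodecanoate | COC(=O)CC(=O)CCC(=C)[C@@H](C(C)=C)CC[C@H](C)CCO[Si](C(C)C)(C(C)C)C(C)C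
F2 | step 10 | methyl 6-{(4R,7S)-7-methyl-3-methylidene-4-(prop-1-en-2-yl)-9-[(triisopropylsilyl)oxy]nonyl}-2-oxo-2H-pyran-5-carboxylate | COC(=O)C1=C(CCC(=C)[C@@H](C(C)=C)CC[C@H](C)CCO[Si](C(C)C)(C(C)C)C(C)C)OC(=O)C=C1
F3 | step 10 | methyl (4aR,5S)-4a-methyl-6-methylidene-5-{(3S)-3-methyl-5-[(triisopropylsilyl)oxy]pentyl}-4,4a,5,6,7,8-hexahydronaphthalene-1-carboxylate | C=C1CCC2=C(C(=O)OC)C=CC[C@]2(C)[C@H]1CC[C@H](C)CCO[Si](C(C)C)(C(C)C)C(C)C
F4 | step 4 | 2-{(2E,6S)-2,6-dimethyl-8-[(triisopropylsilyl)oxy]oct-2-en-1-yl}-4,4,5,5-tetramethyl-1,3,2-dioxaborolane | CC1(C)OB(C/C(C)=C/CC[C@H](C)CCO[Si](C(C)C)(C(C)C)C(C)C)OC1(C)C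
F5 | step 4 | (4S,5R,8S)-1-[(tert-butyldimethylsilyl)oxy]-8-methyl-5-(prop-1-en-2-yl)-10-[(triisopropylsilyl)oxy]decan-4-ol (anti) | C=C(C)[C@H]([C@@H](O)CCCO[Si](C)(C)C(C)(C)C)CC[C@H](C)CCO[Si](C(C)C)(C(C)C)C(C)C
F6 | step 4 | (5R,8S)-1-[(tert-butyldimethylsilyl)oxy]-8-methyl-5-(prop-1-en-2-yl)-10-[(triisopropylsilyl)oxy]decan-4-one | C=C(C)[C@H](C(=O)CCCO[Si](C)(C)C(C)(C)C)CC[C@H](C)CCO[Si](C(C)C)(C(C)C)C(C)C
F7 | step 11 | methyl 15-[(triisopropylsilyl)oxy]-18-norlabd-8(17)-en-19-oate, trans-fused, C4 epimers | C=C1CC[C@@H]2[C@](C)(CCCC2C(=O)OC)[C@H]1CC[C@H](C)CCO[Si](C(C)C)(C(C)C)C(C)C
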